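**Retrosynthetic overview**
- The target is cut at the vinylic C–CH3 bond (alkenyl triflate plus a methylzinc reagent) and at the silyl ether.
- The two C–C bonds between the bicyclo[2.2.2]octene and the lactone come from a stepwise anionic Michael–Michael annulation of the (R)-cryptone dienolate onto O-silylated (+)-altholactone. This ring system is formed last.
- The tetrahydrofuran ring (formed second) comes from a redox-neutral isomerisation of a pyranone lactol. The new carbinol opens a pendant aryl epoxide.
- Key step: the six-membered O-ring (formed first) comes from Achmatowicz oxidative ring expansion of a 2-furyl carbinol (five-membered furan to six-membered pyranone).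
- The furyl epoxy carbinol comes from 2-acetylfuran and benzaldehyde. (R)-Cryptone comes from 3-methylbutanal and methyl vinyl ketone.

Assumption: operations run in one flask without isolation count as one step. The anomeric centre of the pyranone lactol is an inconsequential mixture and is left undefined.

**Step 1**
Reactants: 1 3-methylbutanal; 2 but-3-en-2-one
Product: 4 (R)-cryptone, via keto aldehyde 3 (not isolated)
Conditions: (R)-2-[methoxy(diphenyl)methyl]pyrrolidine (5 mol %), ethyl 3,4-dihydroxybenzoate (20 mol %), neat, 4 °C; then LiOH (cat.), i-PrOH, rt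
Reagents that add atoms: none
Why: Enamine-catalysed asymmetric Michael addition, in which the E-enamine is attacked on the face away from the CPh2OMe group and sets the isopropyl-bearing centre as R, is followed by an intramolecular aldol condensation of the methyl ketone onto the aldehyde that leaves this centre untouched.

**Step 2**
Reactants: 5 2-acetylfuran; 6 benzaldehyde
Product: 7 (E)-1-(furan-2-yl)-3-phenylprop-2-en-1-one
Conditions: NaOH (10 % aq), EtOH, 0 °C → rt
Reagents that add atoms: none
Why: Claisen–Schmidt condensation, whose E1cB dehydration gives only the conjugated E-enone.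

**Step 3**
Reactants: 7 (E)-1-(furan-2-yl)-3-phenylprop-2-en-1-one
Product: 8 furan-2-yl[(2R,3S)-3-phenyloxiran-2-yl]methanone
Conditions: poly-L-leucine, urea·H2O2, DBU, THF, rt
Reagents that add atoms: hydrogen peroxide (delivered as its urea adduct), OO
Why: Juliá–Colonna (Weitz–Scheffer type) nucleophilic epoxidation attacks only the electron-poor alkene, not the furan, and the helical poly-L-leucine sets the trans-(2R,3S) epoxide.

**Step 4**
Reactants: 8 furan-2-yl[(2R,3S)-3-phenyloxiran-2-yl]methanone
Product: 9 (S)-furan-2-yl[(2S,3S)-3-phenyloxiran-2-yl]methanol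
Conditions: RuCl[(S,S)-TsDPEN](p-cymene) (1 mol %), HCO2Na, CTAB (cat.), H2O/CH2Cl2, rt
Reagents that add atoms: none
Why: In this Noyori asymmetric transfer hydrogenation under neutral conditions, the CH/π contact between the cymene ligand and the furyl ring selects the ketone face. This gives the S carbinol (threo to the epoxide oxygen) under catalyst control and spares the epoxide.

**Step 5 (key ring expansion)**
Reactants: 9 (S)-furan-2-yl[(2S,3S)-3-phenyloxiran-2-yl]methanol
Product: 11 (2S)-6-hydroxy-2-[(2R,3S)-3-phenyloxiran-2-yl]-2H-pyran-3(6H)-one, via Z-enedione 10 (not isolated)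
Conditions: NBS (1.05 equiv), NaHCO3, THF/H2O 4:1, 0 °C
Reagents that add atoms: water, O
Why: In the Achmatowicz rearrangement, bromine/water oxidation of the furan (the most electron-rich site) opens it to Z-enedione 10. The carbinol oxygen then closes on the aldehyde, so the five-membered ring becomes the six-membered pyranone while the carbinol C–O bond and its configuration are kept.

**Step 6**
Reactants: 11 (2S)-6-hydroxy-2-[(2R,3S)-3-phenyloxiran-2-yl]-2H-pyran-3(6H)-one
Product: 15 O-triethylsilyl-(+)-altholactone, via ketolactone 12 (not isolated), via cis-hydroxylactone 13 (not isolated), via (+)-altholactone 14 (not isolated)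
Conditions: [Ir(cod)Cl]2 (2.5 mol %), 2,6-dichlorobenzoic acid (30 mol %), CHCl3, 23 → 40 °C; then imidazole, Et3SiCl, 0 °C → rt
Reagents that add atoms: chlorotriethylsilane, CC[Si](Cl)(CC)CC
Why: Proposed new method: a redox-neutral, stereoconvergent isomerisation of lactol 11 into its isomer 14 (both C13H12O4), in which the monovalent iridium alkoxide of the lactol undergoes beta-hydride elimination to ketolactone 12 and an iridium hydride; the hydride returns to the ring ketone anti to the C6 side chain to give cis-carbinol 13, whose hydroxyl, under the weak acid, opens the aryl epoxide at the benzylic carbon (5-endo-tet, inversion), forming the tetrahydrofuran C–O bond and fixing C2, C3 and C7a of altholactone; hydride transfer between 12 and 13 is reversible and only the cis epimer can reach the epoxide, so any trans carbinol is drained back through 12; the closest known reaction types are iridium-catalysed internal transfer hydrogenation of Achmatowicz lactols, metal-catalysed carbinol epimerisation as used in dynamic kinetic resolution, and acid-catalysed 5-endo opening of styrene-type epoxy alcohols; the closing silylation is a standard imidazole-mediated protection.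

**Step 7**
Reactants: 4 (R)-cryptone; 15 O-triethylsilyl-(+)-altholactone
Product: 19 bicyclic alkenyl triflate, via lithium dienolate 16 (not isolated), via Michael adduct enolate 17 (not isolated), via bicyclic ketone enolate 18 (not isolated)
Conditions: LDA (commercial solution), THF, −78 °C; add 15, −78 → 0 °C; Comins reagent, −78 → 0 °C
Reagents that add atoms: Comins reagent, N-(5-chloropyridin-2-yl)bis(trifluoromethanesulfonimide), FC(F)(F)S(=O)(=O)N(c1ccc(Cl)cn1)S(=O)(=O)C(F)(F)F
Why: This is a double Michael annulation followed by enolate O-triflation: kinetic alpha-prime deprotonation gives cross-conjugated dienolate 16, which adds in a lithium-chelated Michael addition to the beta carbon of 15 on its convex face (anti to the ring-fusion C–O bond) and anti to the isopropyl group to give 17, whose lactone enolate closes onto the enone in a second, intramolecular Michael addition with the lactone carbonyl held endo by the lithium bridge, giving the regiodefined enolate 18, so that these three facial preferences set the four new centres.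

**Step 8**
Reactants: 19 bicyclic alkenyl triflate
Product: 21 target CNP0249919.1, via O-triethylsilyl target 20 (not isolated)
Conditions: MeZnCl, Pd(PPh3)4 (5 mol %), THF, 50 °C; then 1 M HCl, THF, rt
Reagents that add atoms: methylzinc chloride, C[Zn]Cl
Why: Negishi coupling (oxidative addition of the alkenyl triflate to zerovalent palladium, transmetalation, reductive elimination) places the methyl group on the triflate carbon without moving the double bond and tolerates the lactone and silyl ether, and the dilute acid then hydrolyses the triethylsilyl ether without touching any stereocentre.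

**Compound list**
1 | 3-methylbutanal (isovaleraldehyde) | CC(C)CC=O | starting material
2 | but-3-en-2-one (methyl vinyl ketone) | CC(=O)C=C | starting material
3 | (2R)-2-isopropyl-5-oxohexanal | CC(=O)CC[C@@H](C=O)C(C)C | intermediate
4 | (R)-cryptone, (4R)-4-isopropylcyclohex-2-en-1-one | O=C1CC[C@H](C(C)C)C=C1 | intermediate
5 | 2-acetylfuran | CC(=O)c1ccco1 | starting material
6 | benzaldehyde | O=Cc1ccccc1 | starting material
7 | (E)-1-(furan-2-yl)-3-phenylprop-2-en-1-one | O=C(/C=C/c1ccccc1)c1ccco1 | intermediate
8 | furan-2-yl[(2R,3S)-3-phenyloxiran-2-yl]methanone (trans epoxide) | O=C(c1ccco1)[C@@H]1O[C@H]1c1ccccc1 | intermediate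
9 | (S)-furan-2-yl[(2S,3S)-3-phenyloxiran-2-yl]methanol (threo epoxy alcohol) | O[C@H](c1ccco1)[C@@H]1O[C@H]1c1ccccc1 | intermediate
10 | (2Z,5S)-5-hydroxy-4-oxo-5-[(2S,3S)-3-phenyloxiran-2-yl]pent-2-enal | O=C/C=C\C(=O)[C@@H](O)[C@@H]1O[C@H]1c1ccccc1 | intermediate
11 | (2S)-6-hydroxy-2-[(2R,3S)-3-phenyloxiran-2-yl]-2H-pyran-3(6H)-one (anomer mixture) | O=C1C=CC(O)O[C@H]1[C@@H]1O[C@H]1c1ccccc1 | intermediate
12 | (6S)-6-[(2R,3S)-3-phenyloxiran-2-yl]-2H-pyran-2,5(6H)-dione | O=C1C=CC(=O)O[C@H]1[C@@H]1O[C@H]1c1ccccc1 | intermediate
13 | (5S,6R)-5-hydroxy-6-[(2R,3S)-3-phenyloxiran-2-yl]-5,6-dihydro-2H-pyran-2-one (5,6-cis) | O=C1O[C@@H]([C@@H]2O[C@H]2c2ccccc2)[C@@H](O)C=C1 | intermediate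
14 | (+)-altholactone, (2R,3R,3aS,7aS)-3-hydroxy-2-phenyl-2,3,3a,7a-tetrahydro-5H-furo[3,2-b]pyran-5-one | O=C1O[C@H]2[C@H](O)[C@@H](c3ccccc3)O[C@H]2C=C1 | intermediate
15 | 3-O-triethylsilyl-(+)-altholactone (configuration as in 14) | O=C1O[C@H]2[C@H](O[Si](CC)(CC)CC)[C@@H](c3ccccc3)O[C@H]2C=C1 | intermediate
16 | lithium (4R)-4-isopropylcyclohexa-1,5-dien-1-olate | [Li]OC1=CC[C@H](C(C)C)C=C1 | intermediate
17 | lithium lactone enolate of the mono-Michael adduct (cryptone C6 bonded to lactone C7, trans to isopropyl, anti to the ring-fusion C–O) | O=C1C=C[C@@H](C(C)C)C[C@@H]1[C@@H]2C=C(O[Li])O[C@H]3[C@H](O[Si](CC)(CC)CC)[C@@H](c4ccccc4)O[C@@H]23 | intermediate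
18 | lithium enolate of the endo-lactone-fused bicyclo[2.2.2]octanone (target skeleton, OLi for CH3, OSiEt3 for OH) | [Li]OC1=C[C@@H]2[C@@H]3C(=O)O[C@H]4[C@H](O[Si](CC)(CC)CC)[C@@H](c5ccccc5)O[C@H]4[C@@H]3[C@H]1C[C@@H]2C(C)C | intermediate
19 | bicyclic alkenyl triflate (target skeleton and configuration, OTf for CH3, OSiEt3 for OH) | FC(F)(F)S(=O)(=O)OC1=C[C@@H]2[C@@H]3C(=O)O[C@H]4[C@H](O[Si](CC)(CC)CC)[C@@H](c5ccccc5)O[C@H]4[C@@H]3[C@H]1C[C@@H]2C(C)C | intermediate
20 | O-triethylsilyl ether of the target | CC1=C[C@@H]2[C@@H]3C(=O)O[C@H]4[C@H](O[Si](CC)(CC)CC)[C@@H](c5ccccc5)O[C@H]4[C@@H]3[C@H]1C[C@@H]2C(C)C | intermediate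
21 | CNP0249919.1 (endo adduct skeleton of (+)-altholactone and (R)-α-phellandrene) | CC1=C[C@@H]2[C@@H]3C(=O)O[C@H]4[C@H](O)[C@@H](c5ccccc5)O[C@H]4[C@@H]3[C@H]1C[C@@H]2C(C)C | target

**Totals**
Total step count: 8. Longest linear sequence: 7 (steps 2 to 8).

**Three steps most likely to fail**

*Step 6, the proposed new isomerisation.*
- Risks: the lactol hydroxyl or the carboxylic acid may open the epoxide before hydride transfer. The iridium hydride may reduce the ene-dione in a conjugate sense. The centre next to the ketone may epimerise while the material cycles through 12.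
- Fallback (known chemistry): it sets out from 11. The lactol is oxidised with Dess–Martin periodinane/NaHCO3 to ketolactone 12, now isolated. Luche reduction (NaBH4, CeCl3·7H2O, MeOH, −78 °C) delivers hydride anti to the side chain and gives cis-hydroxylactone 13. Catalytic camphorsulfonic acid in CH2Cl2 closes the tetrahydrofuran to 14. Et3SiCl/imidazole then brings the material back to the route at 15.

*Step 7, the one-pot Michael–Michael annulation.*
- Risks: the dienolate may act as a base on the gamma hydrogen of 15, leading to ring opening. The sequence may stop after the first addition. The endo/exo ratio may be low.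
- Fallback (changes from an anionic cascade to two separate stages): it sets out from 4 and 15. Dienolate 16 is added to 15 at −78 °C and quenched cold with acetic acid to isolate the neutral mono-Michael adduct F1. Soft enolisation with Me3SiOTf/Et3N in CH2Cl2 gives the silyl ketene acetal F2. This closes by an intramolecular Mukaiyama–Michael addition to the trimethylsilyl enol ether F3. Mild aqueous acid releases the bicyclic ketone F4. LiHMDS (only the CH2 side can enolise) regenerates 18, and Comins reagent brings the material back to the route at 19.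

*Step 4, the catalyst-controlled threo reduction.*
- Risk: the catalyst works against the substrate's erythro bias.
- Fallback (substrate control followed by inversion): it sets out from 8. Chelation-controlled reduction with Zn(BH4)2 in Et2O gives the erythro (R)-carbinol F5. Mitsunobu reaction (4-nitrobenzoic acid, PPh3, DIAD) inverts it to the (S)-4-nitrobenzoate F6. K2CO3/MeOH methanolysis brings the material back to the route at 9.

**Further compounds**
F0 | step 6 | none | none
F1 | step 7 | neutral mono-Michael adduct (enone plus saturated lactone) | O=C1C=C[C@@H](C(C)C)C[C@@H]1[C@@H]2CC(=O)O[C@H]3[C@H](O[Si](CC)(CC)CC)[C@@H](c4ccccc4)O[C@@H]23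
F2 | step 7 | trimethylsilyl ketene acetal of F1 | O=C1C=C[C@@H](C(C)C)C[C@@H]1[C@@H]2C=C(O[Si](C)(C)C)O[C@H]3[C@H](O[Si](CC)(CC)CC)[C@@H](c4ccccc4)O[C@@H]23
F3 | step 7 | trimethylsilyl enol ether of the bicyclic ketone | C[Si](C)(C)OC1=C[C@@H]2[C@@H]3C(=O)O[C@H]4[C@H](O[Si](CC)(CC)CC)[C@@H](c5ccccc5)O[C@H]4[C@@H]3[C@H]1C[C@@H]2C(C)C
F4 | step 7 | endo-lactone-fused bicyclo[2.2.2]octan-2-one (O-triethylsilyl) | O=C1C[C@@H]2[C@@H]3C(=O)O[C@H]4[C@H](O[Si](CC)(CC)CC)[C@@H](c5ccccc5)O[C@H]4[C@@H]3[C@H]1C[C@@H]2C(C)C
F5 | step 4 | (R)-furan-2-yl[(2S,3S)-3-phenyloxiran-2-yl]methanol (erythro) | O[C@@H](c1ccco1)[C@@H]1O[C@H]1c1ccccc1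
F6 | step 4 | (S)-furan-2-yl[(2R,3S)-3-phenyloxiran-2-yl]methyl 4-nitrobenzoate | O=C(O[C@H](c1ccco1)[C@@H]1O[C@H]1c1ccccc1)c1ccc(cc1)[N+](=O)[O-]
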